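All constants are assumed; the result is computed.

- The ratio I carry is the reach n = k_w·c_E/k_d. Here k_w is the rate constant of J + E → E + X, c_E is the charge of E, and k_d is the rate constant of E → Z.

| setting | zeta | delta | epsilon |
|---|---|---|---|
| J | 20 mM | 20 mM | 20 mM |
| Q | 26.0 mM | 26.0 mM | 26.0 mM |
| E | 1.1 mM | 1.1 mM | 1.1 mM |
| G | 1.3 mM | 1.3 mM | 1.3 mM |
| temperature | 70 °C | 40 °C | 100 °C |
| time | 2.5 d | 2.5 d | 2.5 d |

    E → Z (k1 = 0.90 h⁻¹, Ea1 = 126 kJ mol⁻¹)
    G + X ⇌ G.X (K2 = 74 L mol⁻¹, k2 = 380 L mol⁻¹ h⁻¹, Ea2 = 75.0 kJ mol⁻¹, ΔH2 = −2.00 kJ mol⁻¹)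
    Q + G.X ⇌ G + D (K3 = 1.1, k3 = 250 L mol⁻¹ h⁻¹, Ea3 = 59.0 kJ mol⁻¹, ΔH3 = 7.00 kJ mol⁻¹)
    J + E → E + X (k4 = 98 L mol⁻¹ h⁻¹, Ea4 = 67.0 kJ mol⁻¹)
    (constants at 100 °C)

- the constants hold at 100 °C; other temperatures follow from the activation energies and enthalpies

1. the flask that comes out highest in amount of D, in percent of the J charged, or "all alike" when all lie within 1.5 percentage points (zeta / delta / epsilon / all alike)
2. D at the end, in percent of the J charged, zeta
3. D at the end, in percent of the J charged, delta
4. D at the end, in percent of the J charged, epsilon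

- J falls pseudo-first-order, with a fading E in the constant, so I reckon the fraction left: exp(−n·f), where f is the part of E already turned to Z at the reading.
- Each D comes from one X and each X from one J, so the J burned is a ceiling on D.
- In zeta, k_d is 0.0258 h⁻¹ and k_w is 14.8 L mol⁻¹ h⁻¹, so n, the logarithm of the drop in J that E can deliver over its whole life, is 0.632.
- With f at 78.8%, zeta keeps 60.8% of its J, which puts its ceiling at 39.2%.
- Delta has a reach of 4.58, but f is 2.23%, so hardly any of its E dies in the time and its ceiling is 9.70%.
- Epsilon has a reach of 0.120 and f at 100%, so it spends nearly all of that reach and its ceiling is 11.3%.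
- Turned round, epsilon could lead on reach if n grew with heat, and at a fixed charge of E that needs J + E → E + X to have the higher activation energy. Its activation energy stands 59.0 kJ mol⁻¹ below that of E → Z.
- For zeta to lose, less than 28.8% of the J it burns may reach D, because its ceiling is higher than the others. I commit to zeta and reckon no further.
- The forecast gives zeta, with 19% in zeta, 0.9% in delta and 7.3% in epsilon, and says of zeta that “this charge gives the most D, though it is still short of equilibrium”.
- The flask that comes out highest is zeta, with D at 19.1%, against 0.819% in delta and 7.30% in epsilon. That is about half of zeta's ceiling, more than the share it needed. A neighbour of zeta charged with 2.8 mM of E has its reach raised to 1.61, with f unchanged, so I reckon 28.2% of its J left. At 2.50 d that flask holds 28.2% of its J, with D at 33.6%.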